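The 3(2H)-furanone ring O–C10–C1–C2–C3 of the target is treated as a masked 3-methoxy-2-methylfuran, and C9–C8(O)–C4 with its C15 carboxyl as a 2-oxyallyl unit. One furan/oxyallyl (4+3) cycloaddition forms C9–C10 and C3–C4, dearomatises the furan and closes an 8-oxabicyclo[3.2.1]octene that already carries quaternary C10, C1 as an enol ether, the C8 oxygen and the C15 ester. C5–C7 are then annulated as a cyclopentane across C4–C8, and retro-aldol (Grob-type) cleavage of that bond opens the ten-membered ring. The key-step precursors are 3-methoxy-2-methylfuran and methyl 2,4-dibromo-3-oxobutanoate, used as its γ-bromo zinc enolate.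

Key step: step 4

Remark: germacranolide numbering of the target (C1–C15) is used for every intermediate.
Remark: the bis(oxazoline) in step 4 is used as the enantiomer that delivers the drawn configuration. The prolinol antipode in step 6 is assigned by analogy with related reactions; the enantiomeric catalyst is used if the sense of induction proves opposite.
Remark: a concerted Grob fragmentation of a C5 sulfonate in the exo-fused tricycle would need C5–O antiperiplanar to C4–C8 and would then give the ring-trans C4=C5 ester; the ring is therefore opened by retro-aldol of a C5 ketone and the alkene geometry is fixed at the chelated enolate (steps 10–12).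
Remark: compounds 13–15 are C5 epimer mixtures that converge at ketone 16, and 26 is a C2 epimer mixture, so these centres carry no descriptor.

Step 1
Reactants: 1 3-bromofuran
Product: 2 3-methoxyfuran
Conditions: NaOMe, CuBr (10 mol %), MeOH–NMP, 110 °C, sealed tube
Reagents that add atoms: sodium methoxide, C[O-].[Na+]
Why: Ullmann-type copper-catalysed methoxylation of a 3-bromo five-membered heteroarene; no stereocentre is formed.

Step 2
Reactants: 2 3-methoxyfuran
Product: 4 3-methoxy-2-methylfuran, via 2-lithio-3-methoxyfuran 3 (not isolated)
Conditions: n-BuLi, THF, −78 → 0 °C; MeI, −78 °C → rt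
Reagents that add atoms: iodomethane, CI
Why: Directed lithiation at C2, the position flanked by the ring oxygen and the methoxy group, followed by methylation of the furyllithium (metalation–alkylation); no stereocentre is formed.

Step 3
Reactants: 5 methyl acetoacetate
Product: 6 methyl 2,4-dibromo-3-oxobutanoate
Conditions: Br2 (2.0 equiv), CHCl3, 0 °C → rt
Reagents that add atoms: bromine, BrBr
Why: Acid-catalysed α- and γ-bromination of the β-keto ester, the first bromine moving to the γ-position under HBr before the second enters; the α-stereocentre of 6 is racemic and disappears in step 4.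

Step 4
Reactants: 6 methyl 2,4-dibromo-3-oxobutanoate; 4 3-methoxy-2-methylfuran
Product: 8 oxabicyclic enol keto ester, via ethylzinc enolate 7 (not isolated)
Conditions: Et2Zn (1.1 equiv), 2,2′-isopropylidenebis(4-tert-butyl-2-oxazoline) (1.2 equiv; enantiomer chosen for the 1R,5R configuration of 8), toluene–THF, −78 °C; then 4 (2 equiv), −78 → −20 °C; pH 7 buffer
Reagents that add atoms: none
Why: Proposed new method: halogen–zinc exchange at the doubly activated C4–Br gives the chelated zinc enolate 7, and loss of bromide from C9 then generates a 2-oxyallyl cation that stays bound to the bis(oxazoline)zinc centre through the keto ester chelate. The closest known reactions are the zinc- or Et2Zn-promoted (4+3) cycloadditions of α,α′-dibromo ketones with furans, which are racemic, and the asymmetric (4+3) reactions of chelating oxyallyl cations on copper bis(oxazoline) complexes; their combination on a β-keto ester oxyallyl is new. The seven-membered carbocycle is closed by the cycloaddition itself: the methyl-bearing furan carbon (future C10), the most nucleophilic site as the β-carbon of the methoxy enol ether, bonds to the cationic CH2 terminus C9, and the zinc enolate carbon C4 then closes onto the oxocarbenium terminus (future C3). Both bonds form on one furan face, so the oxygen bridge is necessarily cis and C10 and C3 are set together; their absolute sense is decided by the oxazoline tert-butyl groups, which leave one face of the planar chelate open, and C4 is not a stereocentre in enol 8. The step needs regioselectivity (C9 to C10, C4 to C3), secured by the matched polarity of the 3-methoxyfuran and of the ester-substituted oxyallyl, and chemoselectivity, secured by forming 7 before the furan is added so that the positive-bromine C4–Br never meets the electron-rich furan.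

Step 5
Reactants: 9 3-(trimethylsilyl)prop-2-ynal
Product: 10 (E)-5-(trimethylsilyl)pent-2-en-4-ynal
Conditions: Ph3P=CHCHO (1.0 equiv), CH2Cl2, rt
Reagents that add atoms: (triphenylphosphoranylidene)acetaldehyde, O=CC=P(c1ccccc1)(c1ccccc1)c1ccccc1
Why: Wittig olefination with the stabilised formylmethylene ylide, which gives the (E)-enal; no stereocentre is formed.

Step 6
Reactants: 10 (E)-5-(trimethylsilyl)pent-2-en-4-ynal
Product: 11 (2R,3S)-3-[(trimethylsilyl)ethynyl]oxirane-2-carbaldehyde
Conditions: 35 % aq H2O2, (R)-2-{bis[3,5-bis(trifluoromethyl)phenyl](trimethylsilyloxy)methyl}pyrrolidine (10 mol %), CH2Cl2, rt; used without purification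
Reagents that add atoms: hydrogen peroxide, OO
Why: Iminium-catalysed nucleophilic epoxidation of the enal (conjugate addition of hydrogen peroxide, then closure of the enamine onto the O–O bond), the diarylprolinol silyl ether shielding one face of the (E)-iminium ion so that the trans (2R,3S)-epoxide should form.

Step 7
Reactants: 8 oxabicyclic enol keto ester; 11 epoxy aldehyde
Product: 13 aldol adduct (C5 epimers), via titanium enolate 12 (not isolated)
Conditions: LiN(SiMe3)2, THF, −78 °C; ClTi(OiPr)3; 11, −78 → −30 °C; pH 7 buffer
Reagents that add atoms: none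
Why: Aldol addition of the chelated titanium β-keto ester enolate, which takes up the aldehyde on the exo face of C4 (the oxygen-bridge face, away from the C1=C2 bridge) so that the new C4–C5 bond is axial; the C5 configuration is left open because C5 becomes a ketone in step 10, and C6 comes from 11.

Step 8
Reactants: 13 aldol adduct
Product: 14 tricyclic triol
Conditions: Pd(dppf)Cl2 (5 mol %), InI (1.5 equiv), THF–HMPA (4:1), rt
Reagents that add atoms: none
Why: Palladium-catalysed opening of the alkynyl oxirane to an allenylpalladium species, transmetallation to indium and intramolecular Barbier-type SE2′ propargylation of the C8 ketone; the tether on the exo face forces the cis ring fusion (C8–OH axial), the interconverting allenylindium places the alkynyl group of C7 on the convex face cis to C8–OH, and C6 keeps the epoxide configuration.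

Step 9
Reactants: 14 tricyclic triol
Product: 15 C6 silyl ether
Conditions: t-BuMe2SiCl, imidazole, DMF, 0 °C
Reagents that add atoms: tert-butyldimethylsilyl chloride, CC(C)(C)[Si](C)(C)Cl
Why: Silylation of the least hindered hydroxyl, the secondary C6–OH, the C5–OH being neopentylic and the C8–OH tertiary; no stereocentre is formed.

Step 10
Reactants: 15 C6 silyl ether
Product: 16 C5 ketone
Conditions: Dess–Martin periodinane, NaHCO3, CH2Cl2, 0 °C → rt
Reagents that add atoms: none
Why: Dess–Martin oxidation of the remaining secondary alcohol, which removes the undefined C5 centre and makes C4 the α-carbon of a 1,3-dicarbonyl unit.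

Step 11
Reactants: 16 C5 ketone
Product: 18 ring-expanded enol triflate, via potassium enolate 17 (not isolated)
Conditions: KN(SiMe3)2 (1.05 equiv), THF, −78 → 0 °C; PhNTf2, 0 °C → rt
Reagents that add atoms: N-phenylbis(trifluoromethanesulfonimide), O=S(=O)(N(c1ccccc1)S(=O)(=O)C(F)(F)F)C(F)(F)F
Why: Retro-aldol (Grob-type) fragmentation of the tertiary potassium alkoxide cleaves C4–C8 because it releases ring strain and the stabilised β-keto ester enolate 17, which opens the ten-membered ring; 17 equilibrates to the potassium chelate (C5–O cis to the ester, C6 cis to C3, also the geometry the ring prefers) and O-triflation fixes it.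

Step 12
Reactants: 18 ring-expanded enol triflate
Product: 19 keto enoate
Conditions: Pd(OAc)2 (5 mol %), PPh3, HCO2H/Et3N (1:1), DMF, 40 °C
Reagents that add atoms: none
Why: Palladium-catalysed formate hydrogenolysis of the enol triflate (oxidative addition, hydride transfer from formate, reductive elimination), which replaces the triflate by hydrogen with retention of the C4=C5 geometry.

Step 13
Reactants: 19 keto enoate
Product: 21 alkyne diol, via silylalkyne diol 20 (not isolated)
Conditions: i-Bu2AlH, CH2Cl2, −78 °C; then K2CO3, MeOH, rt
Reagents that add atoms: none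
Why: Hydride reduction of the C8 ketone and 1,2-reduction of the enoate ester to C15H2OH, the hydride adding to C8 anti to the C6–C7 bond (1,2-induction) so that C8–OH is cis to the C7 alkynyl group (8R); methanolic carbonate then cleaves the alkynylsilane.

Step 14
Reactants: 21 alkyne diol
Product: 22 C15 silyl ether
Conditions: t-BuMe2SiCl (1.05 equiv), imidazole, CH2Cl2, 0 °C
Reagents that add atoms: tert-butyldimethylsilyl chloride, CC(C)(C)[Si](C)(C)Cl
Why: Selective silylation of the primary allylic C15–OH in the presence of the hindered secondary C8–OH; no stereocentre is formed.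

Step 15
Reactants: 22 C15 silyl ether; 23 tiglic acid
Product: 25 C8 tiglate, via mixed anhydride 24 (not isolated)
Conditions: 23, 2,4,6-trichlorobenzoyl chloride, Et3N, toluene, rt; then 22, DMAP, 40 °C
Reagents that add atoms: none
Why: Yamaguchi esterification, the mixed anhydride acylating C8–OH under DMAP catalysis with retention at C8 and without isomerising the (E)-tigloyl double bond.

Step 16
Reactants: 25 C8 tiglate
Product: 26 α-bromo ketone
Conditions: NBS (1.05 equiv), NaHCO3, THF–H2O, 0 °C
Reagents that add atoms: N-bromosuccinimide, O=C1CCC(=O)N1Br; water, O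
Why: Electrophilic bromination of the enol ether at C2, the most electron-rich alkene, and capture of the C1 oxocarbenium ion by water give the α-bromo ketone with loss of methanol (enol ether bromination–hydrolysis).

Step 17
Reactants: 26 α-bromo ketone
Product: 27 furanone
Conditions: DBU, CH2Cl2, 0 °C → rt
Reagents that add atoms: none
Why: Base-induced dehydrobromination (E2, after epimerisation at C2 where needed) gives the C2=C3 enone of the 3(2H)-furanone in conjugation with C4=C5; no stereocentre is formed.

Step 18
Reactants: 27 furanone
Product: 28 diol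
Conditions: HF·pyridine, pyridine, THF, 0 °C → rt
Reagents that add atoms: none
Why: Fluoride cleavage of both silyl ethers under buffered, non-basic conditions, which avoids migration of the tiglate to the cis C6–OH.

Step 19
Reactants: 28 diol
Product: 29 target
Conditions: PdCl2 (10 mol %), PPh3, SnCl2, CO (7 atm), MeCN, 65 °C
Reagents that add atoms: carbon monoxide, [C-]#[O+]
Why: Palladium-catalysed cyclocarbonylation of the homopropargylic alcohol (alkoxycarbonylpalladium formation and syn addition across the alkyne) builds C12 and the C11=C13 exo-methylene in one step, the cis C6–OH/C7–alkynyl relationship from step 8 giving the cis-fused lactone.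

Compound list
1 | 3-bromofuran | Brc1ccoc1 | starting material
2 | 3-methoxyfuran | COc1ccoc1 | intermediate
3 | 2-lithio-3-methoxyfuran (not isolated) | [Li]c1occc1OC | intermediate
4 | 3-methoxy-2-methylfuran | COc1ccoc1C | intermediate
5 | methyl acetoacetate (methyl 3-oxobutanoate) | COC(=O)CC(C)=O | starting material
6 | methyl 2,4-dibromo-3-oxobutanoate (racemic) | COC(=O)C(Br)C(=O)CBr | intermediate
7 | ethylzinc (Z)-enolate of methyl 4-bromo-3-oxobutanoate, bis(oxazoline) ligand on zinc not drawn (not isolated) | CC[Zn]O/C(CBr)=C\C(=O)OC | intermediate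
8 | methyl (1R,5R)-3-hydroxy-6-methoxy-5-methyl-8-oxabicyclo[3.2.1]octa-2,6-diene-2-carboxylate (enol of the β-keto ester; bridgehead CH is C3, bridgehead C–CH3 is C10) | COC(=O)C1=C(O)C[C@@]2(C)O[C@@H]1C=C2OC | intermediate
9 | 3-(trimethylsilyl)prop-2-ynal | C[Si](C)(C)C#CC=O | starting material
10 | (E)-5-(trimethylsilyl)pent-2-en-4-ynal | C[Si](C)(C)C#C/C=C/C=O | intermediate
11 | (2R,3S)-3-[(trimethylsilyl)ethynyl]oxirane-2-carbaldehyde | O=C[C@@H]1O[C@H]1C#C[Si](C)(C)C | intermediate
12 | tri(isopropoxy)titanium enolate of 8 (not isolated) | COC(=O)C1=C(O[Ti](OC(C)C)(OC(C)C)OC(C)C)C[C@@]2(C)O[C@@H]1C=C2OC | intermediate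
13 | methyl (1R,2S,5R)-2-{hydroxy[(2S,3S)-3-[(trimethylsilyl)ethynyl]oxiran-2-yl]methyl}-6-methoxy-5-methyl-3-oxo-8-oxabicyclo[3.2.1]oct-6-ene-2-carboxylate, both carbinol (C5) epimers; the C4–C5 bond is axial on the oxygen-bridge face | COC(=O)[C@]1(C(O)[C@@H]3O[C@H]3C#C[Si](C)(C)C)C(=O)C[C@@]2(C)O[C@@H]1C=C2OC | intermediate
14 | tricyclic triol: cyclopentane C4–C5–C6–C7–C8 cis-fused to the oxygen-bridge face of the oxabicycle; C5–OH (both epimers); C6–OH, C7–C≡C–SiMe3 and tertiary C8–OH all on the convex face; CO2Me on C4 | COC(=O)[C@@]12C(O)[C@H](O)[C@H](C#C[Si](C)(C)C)[C@@]2(O)C[C@@]3(C)O[C@@H]1C=C3OC | intermediate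
15 | 14 with the C6 hydroxyl as its tert-butyldimethylsilyl ether | COC(=O)[C@@]12C(O)[C@H](O[Si](C)(C)C(C)(C)C)[C@H](C#C[Si](C)(C)C)[C@@]2(O)C[C@@]3(C)O[C@@H]1C=C3OC | intermediate
16 | C5 ketone of 15 (β-keto ester with tertiary C8–OH) | COC(=O)[C@@]12C(=O)[C@H](O[Si](C)(C)C(C)(C)C)[C@H](C#C[Si](C)(C)C)[C@@]2(O)C[C@@]3(C)O[C@@H]1C=C3OC | intermediate
17 | potassium enolate of the ring-expanded β-keto ester: ten-membered ring C1–C10 with O bridging C3 and C10; enolate oxygen on C5 cis to the ester on C4 (not isolated) | C[Si](C)(C)C#C[C@H]1[C@@H](O[Si](C)(C)C(C)(C)C)/C(O[K])=C(/C(=O)OC)[C@H]2C=C(OC)[C@@](C)(CC1=O)O2 | intermediate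
18 | enol triflate: ten-membered ring C1–C10, O bridge C3–C10, C1=C2 methyl enol ether, C4=C5 with CO2Me on C4 and OTf on C5 (OTf cis to the ester, C6 cis to C3), C6–OSiMe2t-Bu, C7–C≡C–SiMe3, C8 ketone; C6, C7 and C10 configured as in 29 | C[Si](C)(C)C#C[C@H]1[C@@H](O[Si](C)(C)C(C)(C)C)/C(OS(=O)(=O)C(F)(F)F)=C(/C(=O)OC)[C@H]2C=C(OC)[C@@](C)(CC1=O)O2 | intermediate
19 | keto enoate: 18 with hydrogen in place of OTf (H5 cis to the ester, C6 cis to C3) | C[Si](C)(C)C#C[C@H]1[C@@H](O[Si](C)(C)C(C)(C)C)/C=C(/C(=O)OC)[C@H]2C=C(OC)[C@@](C)(CC1=O)O2 | intermediate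
20 | silylalkyne diol: 19 with C8–OH (cis to the C7 alkynyl group, configured as in 29) and C15H2OH (not isolated) | C[Si](C)(C)C#C[C@H]1[C@@H](O[Si](C)(C)C(C)(C)C)/C=C(/CO)[C@H]2C=C(OC)[C@@](C)(C[C@H]1O)O2 | intermediate
21 | alkyne diol: 20 with a terminal alkyne on C7; (6S,7R,8R,10R) | C#C[C@H]1[C@@H](O[Si](C)(C)C(C)(C)C)/C=C(/CO)[C@H]2C=C(OC)[C@@](C)(C[C@H]1O)O2 | intermediate
22 | 21 with the C15 hydroxyl as its tert-butyldimethylsilyl ether | C#C[C@H]1[C@@H](O[Si](C)(C)C(C)(C)C)/C=C(/CO[Si](C)(C)C(C)(C)C)[C@H]2C=C(OC)[C@@](C)(C[C@H]1O)O2 | intermediate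
23 | tiglic acid, (E)-2-methylbut-2-enoic acid | C/C=C(\C)C(=O)O | starting material
24 | tiglic 2,4,6-trichlorobenzoic anhydride (not isolated) | C/C=C(\C)C(=O)OC(=O)c1c(Cl)cc(Cl)cc1Cl | intermediate
25 | C8 tiglate of 22 | C#C[C@H]1[C@@H](O[Si](C)(C)C(C)(C)C)/C=C(/CO[Si](C)(C)C(C)(C)C)[C@H]2C=C(OC)[C@@](C)(C[C@H]1OC(=O)/C(C)=C/C)O2 | intermediate
26 | α-bromo ketone: 25 with C1 ketone and bromine on C2 (both C2 epimers) | C#C[C@H]1[C@@H](O[Si](C)(C)C(C)(C)C)/C=C(/CO[Si](C)(C)C(C)(C)C)[C@H]2C(Br)C(=O)[C@@](C)(C[C@H]1OC(=O)/C(C)=C/C)O2 | intermediate
27 | furanone: C1 ketone, C2=C3, ring oxygen C3–O–C10; both silyl ethers, the C8 tiglate and the C7 ethynyl group in place | C#C[C@H]1[C@@H](O[Si](C)(C)C(C)(C)C)/C=C(/CO[Si](C)(C)C(C)(C)C)C2=CC(=O)[C@@](C)(C[C@H]1OC(=O)/C(C)=C/C)O2 | intermediate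
28 | diol: 27 with free C6–OH and C15–OH; C6–OH cis to the C7 ethynyl group | C#C[C@H]1[C@@H](O)/C=C(/CO)C2=CC(=O)[C@@](C)(C[C@H]1OC(=O)/C(C)=C/C)O2 | intermediate
29 | target CNP0269689.6, (4Z,6S,7R,8R,10R) | C=C1C(=O)O[C@H]2/C=C(/CO)C3=CC(=O)[C@@](C)(C[C@@H](OC(=O)/C(C)=C/C)[C@@H]12)O3 | target

Total step count: 19. Longest linear sequence: 16 steps (1, 2, 4, 7–19).

Steps most likely to fail

Step 4 (the proposed new method). The zinc enolate may ionise too slowly and simply be protonated, the stepwise pathway may collapse to (3+2) adducts or the reversed regiochemistry, or the ligand may discriminate the furan faces poorly and give low enantiomeric purity. The fallback uses known chemistry and sets out from 4 and 6: a ligand-free reductive (4+3) cycloaddition with zinc–copper couple in THF, the established racemic oxyallyl/furan reaction, should give the racemic cycloadduct F1. Its enantiomers are separated by preparative chromatography on a chiral stationary phase with supercritical CO2, and the (1R,5R) enantiomer returns to the route as 8.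

Step 7. The aldol addition may revert at the crowded quaternary C4 (retro-aldol of a stabilised enolate, low conversion), or the epoxide may migrate in the metal aldolate. The fallback sets out from 8: silylation (Me3SiCl, Et3N) gives the trimethylsilyl enol ether F2. A fluoride-initiated silyl-transfer aldol with 11 (catalytic Bu4N[Ph3SiF2], THF, −78 → 0 °C) then traps the aldolate irreversibly as the O-silylated aldol adduct F3; no Lewis acid is present, so the C1 enol ether stays a spectator. HF·pyridine buffered with pyridine removes the O-silyl group and the route is rejoined at 13.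

Step 8. Addition of the allenylindium to the hindered C8 ketone may be slow, so that protonation to an allene or intermolecular reactions take over. The fallback sets out from 13 and replaces the polar organometallic by a radical closure: titanocene monochloride (trivalent titanium, from Cp2TiCl2 and Mn dust, THF) opens the oxirane by single-electron transfer at the propargylic C7–O bond, the C7 radical adds 5-exo to the C8 ketone and a second equivalent reduces the alkoxy radical. This returns to the route at 14 and makes no compound outside the list (entry F0).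

Further compounds
F1 | step 4 | racemic methyl 3-hydroxy-6-methoxy-5-methyl-8-oxabicyclo[3.2.1]octa-2,6-diene-2-carboxylate (racemic 8) | COC(=O)C1=C(O)CC2(C)OC1C=C2OC
F2 | step 7 | trimethylsilyl enol ether of 8 | COC(=O)C1=C(O[Si](C)(C)C)C[C@@]2(C)O[C@@H]1C=C2OC
F3 | step 7 | C5 trimethylsilyl ether of aldol adduct 13 | COC(=O)[C@]1(C(O[Si](C)(C)C)[C@@H]3O[C@H]3C#C[Si](C)(C)C)C(=O)C[C@@]2(C)O[C@@H]1C=C2OC
F0 | step 8 | none | none
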